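The runs stem from a simulated flask for an exercise.

The blue run, charged at 0.067 M, loses starting complex quickly: 63.4 % is left at 15.0 min, beside 18.5 % of complex with one exchanged, so 18.1 % of the charge is already in some unread form. The red run is the flask in question, and from 50.0 min on its readings show no trend beyond their scatter. Its readings average 51.4 % starting complex and 13.7 % complex with one exchanged.

| flask | starting complex | incoming ligand | remark | time |
|---|---|---|---|---|
| red | 0.10 M | 2.5 equiv | the very flask that is asked about, followed so far |  |
| blue | 0.067 M | 2.5 equiv | run made earlier |  |
| flask | 0.10 M | 2.50 equiv |  | 6.0 h |

| run | time / min | complex with one exchanged / % | starting complex / % |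
|---|---|---|---|
| red | 30.0 | 14.3 | 52.1 |
| red | 50.0 | 13.3 | 51.8 |
| red | 90.0 | 13.3 | 51.0 |
| red | 180 | 13.3 | 51.4 |
| red | 360 | 14.1 | 50.9 |
| blue | 1.33 | 5.3 | 94.8 |
| blue | 4.00 | 11.8 | 83.9 |
| blue | 6.00 | 15.4 | 78.0 |
| blue | 10.0 | 19.3 | 69.1 |
| blue | 15.0 | 18.5 | 63.4 |

(scatter of a reading: 0.5 percentage points)

- theta: at 6.0 h add starting complex, 50.0 % of the amount charged, then wait 3.0 h
- zeta: at 6.0 h add incoming ligand, 100 % of the amount charged, then wait 3.0 h
- alpha: at 6.0 h take out 90 % of the complex with one exchanged then present, then wait 3.0 h
- delta: change nothing and wait 3.0 h more

- complex with one exchanged that was removed still counts
- additions bring no volume worth counting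

1. complex with one exchanged, in percent of the starting complex first charged, at 6.0 h
2. the option that brings most further complex with one exchanged ("none" if no option brings more than 2 percentage points) (theta / zeta / alpha / delta / none)
3. complex with one exchanged present, with what was taken out counted in, in percent of the starting complex first charged, after zeta
4. complex with one exchanged present, with what was taken out counted in, in percent of the starting complex first charged, after delta

Two extreme versions can be solved in the head. If the reaction stopped at the first exchange, the 48.6 % lost from the starting complex in the red run would have to stand as complex with one exchanged, but the red run reads 13.7 % of it. If both exchanges ran one way, the fraction left of both complexes would head for zero. The red run lies between, so I read the missing 34.9 % as complex with two exchanged and both steps as reversible, which is thermodynamic control.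

Each step uses one incoming ligand and releases one leaving ligand, so the ligands cancel from a quotient: complex with one exchanged squared, over starting complex times complex with two exchanged. The red run reads it as 0.104. With the three shares summing to the amount present, complex with one exchanged peaks when the other two are equal. That gives the ceiling share, 13.9 %: the root of the quotient over two plus that root.

The red flask stands close to it, so by my reckoning more incoming ligand gains nothing. Adding starting complex gains up to 7.2 percentage points. Taking out 12.3 % and letting the rest refill gains 11 points.

The forecast gives 13.7 % now, alpha best, 13.6 % after zeta and 13.7 % after delta, and it says of complex with one exchanged under zeta that “it sits near its maximum”.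

The flask gives 13.7 % and alpha as best, gaining 11 points against 5.5 points for theta, with 13.6 % after zeta and 13.7 % after delta.

    starting complex + incoming ligand ⇌ leaving ligand + complex with one exchanged (K = 0.130, k = 0.280 M⁻¹ min⁻¹)
    complex with one exchanged + incoming ligand ⇌ leaving ligand + complex with two exchanged (K = 1.20, k = 0.510 M⁻¹ min⁻¹)
    complex with one exchanged ⇌ isomer of the product (K = 0.110, k = 0.0990 min⁻¹)

In the flask, the relaxation half-lives of the two exchanges are 2.59 min and 4.89 min, short against 6.0 h. At that time the backward rates stand at 100 % and 100 % of the forward ones. The zeta value lies close to the ceiling of 13.9 %. The neighbour with 4.20 equiv of incoming ligand holds 47.1 % of complex with two exchanged and, close to that same ceiling, 13.8 % of complex with one exchanged.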